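**Strategy.** The route rests on cutting the C2–C3 bond of ring C. The flavanone hides two carbonyl partners: C2, bonded to O1 and to the ring B aryl, is a masked aldehyde carbon at the acetal oxidation level, and C3–C4 belongs to the ring A methyl ketone in its enol form. Both halves are stored in a racemic 2-aryl-4-methylidene-4H-1,3-benzodioxine, assembled from a ring B aldehyde and 2,4,6-trihydroxybenzoic acid by acylal formation and lactone methylenation. A chiral confined Brønsted acid ionises C2–O3 and returns enol carbon C3 to C2. This one operation forms C2–C3, turns the dioxine into ring C and sets the (2S) centre.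

Key step: step 9

Assumption: "IDPi" is the confined imidodiphosphorimidate acid built from two like-configured 3,3'-bis[3,5-bis(trifluoromethyl)phenyl]-BINOL units with P=N–SO2CF3 groups; its sense of induction cannot be predicted with certainty, so the catalyst antipode that leads to the (2S) product is assigned from the first run.

Step 1
Reactants: 1 4-bromo-2-methoxyphenol; 2 3-methylbut-2-enoic acid
Product: 4 6-bromo-8-methoxy-2,2-dimethylchroman-4-one, via hydroxyaryl enone 3 (not isolated)
Conditions: P2O5/MeSO3H (Eaton's reagent), 70 °C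
Reagents that add atoms: none
Why: Friedel–Crafts acylation at the only free position ortho to the phenol (the para position carries bromine), followed by intramolecular oxa-Michael addition of the phenol to the enone, is the standard one-pot entry to 2,2-dimethylchroman-4-ones.

Step 2
Reactants: 4 6-bromo-8-methoxy-2,2-dimethylchroman-4-one
Product: 5 6-bromo-8-hydroxy-2,2-dimethylchroman-4-one
Conditions: BBr3, CH2Cl2, −78 to 0 °C; then H2O
Reagents that add atoms: none
Why: Lewis acid ether cleavage, in which BBr3 binds the more basic methoxy oxygen (the ring oxygen is a vinylogous ester oxygen) and bromide removes the methyl group by SN2 attack.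

Step 3
Reactants: 5 6-bromo-8-hydroxy-2,2-dimethylchroman-4-one
Product: 6 8-(benzyloxy)-6-bromo-2,2-dimethylchroman-4-one
Conditions: BnBr, K2CO3, DMF, rt
Reagents that add atoms: benzyl bromide, BrCc1ccccc1
Why: Williamson etherification of the only phenol should install a protecting group that survives every later step and falls in the final hydrogenolysis.

Step 4
Reactants: 6 8-(benzyloxy)-6-bromo-2,2-dimethylchroman-4-one
Product: 7 8-(benzyloxy)-6-bromo-2,2-dimethylspiro[chromane-4,2'-[1,3]dioxolane]
Conditions: HOCH2CH2OH, TsOH·H2O (cat.), toluene, reflux, Dean–Stark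
Reagents that add atoms: ethylene glycol, OCCO
Why: Acid-catalysed ketalisation driven by azeotropic removal of water masks the ring B ketone against the organolithium of step 5 and the titanium methylidene of step 8.

Step 5
Reactants: 7 8-(benzyloxy)-6-bromo-2,2-dimethylspiro[chromane-4,2'-[1,3]dioxolane]
Product: 9 8-(benzyloxy)-2,2-dimethylspiro[chromane-4,2'-[1,3]dioxolane]-6-carbaldehyde, via aryllithium 8 (not isolated)
Conditions: n-BuLi, THF, −78 °C; DMF; then H2O
Reagents that add atoms: N,N-dimethylformamide, CN(C)C=O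
Why: Bromine–lithium exchange at −78 °C is faster than any deprotonation, and the aryllithium is formylated by DMF (Bouveault formylation) while ketal and benzyl ether stay inert.

Step 6
Reactants: 9 8-(benzyloxy)-2,2-dimethylspiro[chromane-4,2'-[1,3]dioxolane]-6-carbaldehyde; 10 2,4,6-trihydroxybenzoic acid
Product: 13 2-[8-(benzyloxy)-2,2-dimethylspiro[chromane-4,2'-[1,3]dioxolan]-6-yl]-5,7-dihydroxy-4H-1,3-benzodioxin-4-one (racemic), via persilylated acid 11 (not isolated), via bis(trimethylsilyl) ether 12 (not isolated)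
Conditions: 10, BSA, CH2Cl2, rt; then 9, TMSOTf (cat.), −78 to −40 °C; pyridine quench; THF–H2O–AcOH, rt
Reagents that add atoms: none
Why: TMSOTf-catalysed condensation of a silyl ester/silyl ether pair with an aldehyde (Noyori-type acetalisation, the dioxanone-forming stage of a Petasis–Ferrier union) closes the acylal under aprotic low-temperature conditions that spare the dioxolane, which protic anhydride media would not; the acetal carbon forms racemic, which does not matter.

Step 7
Reactants: 13 2-[8-(benzyloxy)-2,2-dimethylspiro[chromane-4,2'-[1,3]dioxolan]-6-yl]-5,7-dihydroxy-4H-1,3-benzodioxin-4-one (racemic)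
Product: 14 5,7-bis(benzyloxy)-2-[8-(benzyloxy)-2,2-dimethylspiro[chromane-4,2'-[1,3]dioxolan]-6-yl]-4H-1,3-benzodioxin-4-one (racemic)
Conditions: BnBr, K2CO3, DMF, 50 °C
Reagents that add atoms: benzyl bromide, BrCc1ccccc1
Why: Williamson etherification benzylates the free 7-OH and, on warming, the hydrogen-bonded 5-OH, as with the acetonide of the same acid, and carbonate is too weak a nucleophile to open the acylal lactone.

Step 8
Reactants: 14 5,7-bis(benzyloxy)-2-[8-(benzyloxy)-2,2-dimethylspiro[chromane-4,2'-[1,3]dioxolan]-6-yl]-4H-1,3-benzodioxin-4-one (racemic)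
Product: 15 5,7-bis(benzyloxy)-2-[8-(benzyloxy)-2,2-dimethylspiro[chromane-4,2'-[1,3]dioxolan]-6-yl]-4-methylidene-4H-1,3-benzodioxine (racemic)
Conditions: (C5H5)2Ti(CH3)2, toluene, 65 °C, dark; filtration through basic Al2O3
Reagents that add atoms: dimethyltitanocene, [CH3-].[CH3-].[Ti+4].c1cc[cH-]c1.c1cc[cH-]c1
Why: Petasis methylenation, in which thermally formed (C5H5)2Ti=CH2 undergoes [2+2] addition and cycloreversion with the lactone carbonyl, the only carbonyl present, as in the methylenation of 1,3-dioxan-4-ones; the non-acidic conditions should preserve the acid-labile enol acetal.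

Step 9
Reactants: 15 5,7-bis(benzyloxy)-2-[8-(benzyloxy)-2,2-dimethylspiro[chromane-4,2'-[1,3]dioxolan]-6-yl]-4-methylidene-4H-1,3-benzodioxine (racemic)
Product: 17 (2S)-5,7-bis(benzyloxy)-2-[8-(benzyloxy)-2,2-dimethylspiro[chromane-4,2'-[1,3]dioxolan]-6-yl]chroman-4-one, via oxocarbenium enol ion pair 16 (not isolated)
Conditions: chiral IDPi (5 mol %) of the sense that gives (2S)-17, 5 Å MS, toluene, −40 °C; Et3N quench
Reagents that add atoms: none
Why: Proposed new method: the acid protonates enol ether oxygen O3 and the C2–O3 bond ionises, giving an O1-aryl oxocarbenium ion at C2 (stabilised by O1 and by the ring B oxygen para to C2) that stays tethered through O1 to the freed ring A ketone enol, whose carbon C3 then adds to C2 before proton loss to the anion releases the ketone. The closest known reactions are the Lewis acid-promoted Petasis–Ferrier rearrangement of 4-methylidene-1,3-dioxanes to tetrahydropyran-4-ones and the chiral phosphoric acid-catalysed aza-Petasis–Ferrier rearrangement of hemiaminal vinyl ethers; an oxygen-to-carbon shift of a benzodioxine under chiral Brønsted acid ion-pair control has not been shown. Ring C closes in a 6-(enolendo)-endo-trig mode, with the C2=O1 and C3=C4 π bonds both inside the new six-membered ring; this is stereoelectronically allowed and makes C–C bond formation effectively irreversible, whereas return of O3 to C2 or cleavage of C2–O1 only regenerates 15. The C2 stereocentre is controlled solely by the chiral counter-anion, which covers one face of the planar oxocarbenium carbon while hydrogen-bonding the enol OH, and because ionisation erases the acetal configuration both enantiomers of 15 should converge on (2S)-17. The step needs enantiofacial selectivity (confined anion), ionisation of the aryl vinyl acetal in preference to the ring B dioxolane (better leaving group, more stabilised cation, and dioxolane opening is degenerate without water) and strict exclusion of water (molecular sieves) so that C-protonation of the enol ether cannot end in hydrolysis.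

Step 10
Reactants: 17 (2S)-5,7-bis(benzyloxy)-2-[8-(benzyloxy)-2,2-dimethylspiro[chromane-4,2'-[1,3]dioxolan]-6-yl]chroman-4-one
Product: 18 (2S)-5,7-bis(benzyloxy)-2-[8-(benzyloxy)-2,2-dimethyl-4-oxochroman-6-yl]chroman-4-one
Conditions: 1 M HCl, THF, rt
Reagents that add atoms: water, O
Why: Acid-catalysed ketal hydrolysis proceeds through an aryl-stabilised oxocarbenium ion under conditions too mild to cleave benzyl ethers or to open the flavanone ring, so C2 should keep its configuration.

Step 11
Reactants: 18 (2S)-5,7-bis(benzyloxy)-2-[8-(benzyloxy)-2,2-dimethyl-4-oxochroman-6-yl]chroman-4-one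
Product: 19 (2S)-5,7-dihydroxy-2-(8-hydroxy-2,2-dimethyl-4-oxochroman-6-yl)chroman-4-one (CNP0303522.1)
Conditions: H2 (1 atm), Pd/C, EtOAc–MeOH, rt
Reagents that add atoms: none
Why: Hydrogenolysis of the three aryl benzyl ethers under neutral conditions is the usual last step of flavanone syntheses and should leave both aryl ketones, the C2–O1 bond and the base-sensitive C2 centre untouched.

**Compound list**

1 | 4-bromo-2-methoxyphenol | COc1cc(Br)ccc1O | starting material
2 | 3-methylbut-2-enoic acid | CC(C)=CC(O)=O | starting material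
3 | 1-(5-bromo-2-hydroxy-3-methoxyphenyl)-3-methylbut-2-en-1-one (hydroxyaryl enone, not isolated) | COc1cc(Br)cc(C(=O)C=C(C)C)c1O | intermediate
4 | 6-bromo-8-methoxy-2,2-dimethylchroman-4-one | COc1cc(Br)cc2C(=O)CC(C)(C)Oc12 | intermediate
5 | 6-bromo-8-hydroxy-2,2-dimethylchroman-4-one | Oc1cc(Br)cc2C(=O)CC(C)(C)Oc12 | intermediate
6 | 8-(benzyloxy)-6-bromo-2,2-dimethylchroman-4-one | CC1(C)CC(=O)c2cc(Br)cc(OCc3ccccc3)c2O1 | intermediate
7 | 8-(benzyloxy)-6-bromo-2,2-dimethylspiro[chromane-4,2'-[1,3]dioxolane] | CC1(C)CC2(OCCO2)c2cc(Br)cc(OCc3ccccc3)c2O1 | intermediate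
8 | [8-(benzyloxy)-2,2-dimethylspiro[chromane-4,2'-[1,3]dioxolan]-6-yl]lithium (aryllithium, not isolated) | [Li]c1cc(OCc2ccccc2)c2OC(C)(C)CC3(OCCO3)c2c1 | intermediate
9 | 8-(benzyloxy)-2,2-dimethylspiro[chromane-4,2'-[1,3]dioxolane]-6-carbaldehyde | CC1(C)CC2(OCCO2)c2cc(C=O)cc(OCc3ccccc3)c2O1 | intermediate
10 | 2,4,6-trihydroxybenzoic acid | OC(=O)c1c(O)cc(O)cc1O | starting material
11 | trimethylsilyl 2,4,6-tris(trimethylsilyloxy)benzoate (persilylated acid, not isolated) | C[Si](C)(C)OC(=O)c1c(O[Si](C)(C)C)cc(O[Si](C)(C)C)cc1O[Si](C)(C)C | intermediate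
12 | 2-[8-(benzyloxy)-2,2-dimethylspiro[chromane-4,2'-[1,3]dioxolan]-6-yl]-5,7-bis(trimethylsilyloxy)-4H-1,3-benzodioxin-4-one (racemic, not isolated) | CC1(C)CC2(OCCO2)c2cc(C3OC(=O)c4c(O[Si](C)(C)C)cc(O[Si](C)(C)C)cc4O3)cc(OCc3ccccc3)c2O1 | intermediate
13 | 2-[8-(benzyloxy)-2,2-dimethylspiro[chromane-4,2'-[1,3]dioxolan]-6-yl]-5,7-dihydroxy-4H-1,3-benzodioxin-4-one (racemic) | CC1(C)CC2(OCCO2)c2cc(C3OC(=O)c4c(O)cc(O)cc4O3)cc(OCc3ccccc3)c2O1 | intermediate
14 | 5,7-bis(benzyloxy)-2-[8-(benzyloxy)-2,2-dimethylspiro[chromane-4,2'-[1,3]dioxolan]-6-yl]-4H-1,3-benzodioxin-4-one (racemic) | CC1(C)CC2(OCCO2)c2cc(C3OC(=O)c4c(OCc5ccccc5)cc(OCc5ccccc5)cc4O3)cc(OCc3ccccc3)c2O1 | intermediate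
15 | 5,7-bis(benzyloxy)-2-[8-(benzyloxy)-2,2-dimethylspiro[chromane-4,2'-[1,3]dioxolan]-6-yl]-4-methylidene-4H-1,3-benzodioxine (racemic) | CC1(C)CC2(OCCO2)c2cc(C3OC(=C)c4c(OCc5ccccc5)cc(OCc5ccccc5)cc4O3)cc(OCc3ccccc3)c2O1 | intermediate
16 | O1-aryl oxocarbenium ion bearing the ring A ketone enol, paired with the chiral anion (cation drawn, not isolated) | C=C(O)c1c(OCc2ccccc2)cc(OCc2ccccc2)cc1[O+]=Cc1cc(OCc2ccccc2)c2OC(C)(C)CC3(OCCO3)c2c1 | intermediate
17 | (2S)-5,7-bis(benzyloxy)-2-[8-(benzyloxy)-2,2-dimethylspiro[chromane-4,2'-[1,3]dioxolan]-6-yl]chroman-4-one | CC1(C)CC2(OCCO2)c2cc([C@@H]3CC(=O)c4c(OCc5ccccc5)cc(OCc5ccccc5)cc4O3)cc(OCc3ccccc3)c2O1 | intermediate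
18 | (2S)-5,7-bis(benzyloxy)-2-[8-(benzyloxy)-2,2-dimethyl-4-oxochroman-6-yl]chroman-4-one | CC1(C)CC(=O)c2cc([C@@H]3CC(=O)c4c(OCc5ccccc5)cc(OCc5ccccc5)cc4O3)cc(OCc3ccccc3)c2O1 | intermediate
19 | (2S)-5,7-dihydroxy-2-(8-hydroxy-2,2-dimethyl-4-oxochroman-6-yl)chroman-4-one (CNP0303522.1) | CC1(C)CC(=O)c2cc([C@@H]3CC(=O)c4c(O)cc(O)cc4O3)cc(O)c2O1 | target

**Totals.** Total step count: 11. Longest linear sequence: 11 steps (1 to 19; compound 10 is purchased and enters in step 6).

**Steps most likely to fail**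

1. Step 9 (proposed new method). The chiral anion may fail to discriminate the faces of the large, mobile oxocarbenium ion. C-protonation of the electron-rich enol ether followed by hydrolysis may outrun recombination. The acid may also be held up by reversible opening of the dioxolane.
 Fallback (known chemistry, rhodium-catalysed asymmetric conjugate addition of arylboronic acids to chromones): it sets out from bromide 7 and comes back at 17. Lithiation of 7 to 8 (n-BuLi, THF, −78 °C), borylation with B(OiPr)3 and aqueous work-up should give [8-(benzyloxy)-2,2-dimethylspiro[chromane-4,2'-[1,3]dioxolan]-6-yl]boronic acid F1. Purchased 5,7-dihydroxy-4H-chromen-4-one F2 is benzylated (BnBr, K2CO3, DMF, 70 °C) to 5,7-bis(benzyloxy)-4H-chromen-4-one F3. F1 is added to F3 with [Rh(OH)(C8H12)]2 (monovalent rhodium, C8H12 = cycloocta-1,5-diene) and the electron-poor bisphosphine MeO-F12-BIPHEP (antipode chosen for 2S) in toluene/H2O, which should give 17.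

2. Step 8. Lewis acidic titanium species may ionise the acylal, or the enol acetal may hydrolyse during isolation.
 Fallback: it sets out from aldehyde 9 and comes back at 17, bypassing 14, 15 and step 9. Claisen–Schmidt condensation of 9 with purchased 1-[2,4-bis(benzyloxy)-6-hydroxyphenyl]ethan-1-one F4 (KOH, EtOH/THF, rt) should give (E)-1-[2,4-bis(benzyloxy)-6-hydroxyphenyl]-3-[8-(benzyloxy)-2,2-dimethylspiro[chromane-4,2'-[1,3]dioxolan]-6-yl]prop-2-en-1-one F5. Oxa-Michael closure (NaOAc, EtOH, reflux) gives racemic 5,7-bis(benzyloxy)-2-[8-(benzyloxy)-2,2-dimethylspiro[chromane-4,2'-[1,3]dioxolan]-6-yl]chroman-4-one F6. Kinetic resolution by asymmetric transfer hydrogenation (RuCl[TsDPEN](p-cymene), divalent ruthenium, HCO2H/Et3N; the catalyst antipode that reduces the (2R) ketone) should leave (2S)-17. The other enantiomer is converted into (2R,4R)-5,7-bis(benzyloxy)-2-[8-(benzyloxy)-2,2-dimethylspiro[chromane-4,2'-[1,3]dioxolan]-6-yl]chroman-4-ol F7, which is removed by chromatography.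

3. Step 6. The silylated phloroglucinol ring may be C-alkylated by the activated aldehyde, the aryl silyl ether may add too slowly, or the dihydroxy acylal may open during desilylation and the benzylation of step 7.
 Fallback: it sets out from acid 10 and comes back at 14, so that ring A is benzylated before the union and step 7 falls away. Acetone, (CF3CO)2O and CF3CO2H convert 10 into 5,7-dihydroxy-2,2-dimethyl-4H-1,3-benzodioxin-4-one F8. Benzylation (BnBr, K2CO3, DMF) gives 5,7-bis(benzyloxy)-2,2-dimethyl-4H-1,3-benzodioxin-4-one F9. Hydrolysis (KOH, aq. THF/MeOH, then HCl) gives 2,4-bis(benzyloxy)-6-hydroxybenzoic acid F10. BSA converts F10 into trimethylsilyl 2,4-bis(benzyloxy)-6-(trimethylsilyloxy)benzoate F11, which is condensed with 9 (TMSOTf cat., CH2Cl2, −78 °C) to give 14.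

**Further compounds**

F1 | step 9 | [8-(benzyloxy)-2,2-dimethylspiro[chromane-4,2'-[1,3]dioxolan]-6-yl]boronic acid | CC1(C)CC2(OCCO2)c2cc(B(O)O)cc(OCc3ccccc3)c2O1
F2 | step 9 | 5,7-dihydroxy-4H-chromen-4-one (purchased) | O=c1ccoc2cc(O)cc(O)c12
F3 | step 9 | 5,7-bis(benzyloxy)-4H-chromen-4-one | O=c1ccoc2cc(OCc3ccccc3)cc(OCc3ccccc3)c12
F4 | step 8 | 1-[2,4-bis(benzyloxy)-6-hydroxyphenyl]ethan-1-one (purchased) | CC(=O)c1c(O)cc(OCc2ccccc2)cc1OCc1ccccc1
F5 | step 8 | (E)-1-[2,4-bis(benzyloxy)-6-hydroxyphenyl]-3-[8-(benzyloxy)-2,2-dimethylspiro[chromane-4,2'-[1,3]dioxolan]-6-yl]prop-2-en-1-one | CC1(C)CC2(OCCO2)c2cc(/C=C/C(=O)c3c(O)cc(OCc4ccccc4)cc3OCc3ccccc3)cc(OCc3ccccc3)c2O1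
F6 | step 8 | racemic 5,7-bis(benzyloxy)-2-[8-(benzyloxy)-2,2-dimethylspiro[chromane-4,2'-[1,3]dioxolan]-6-yl]chroman-4-one | CC1(C)CC2(OCCO2)c2cc(C3CC(=O)c4c(OCc5ccccc5)cc(OCc5ccccc5)cc4O3)cc(OCc3ccccc3)c2O1
F7 | step 8 | (2R,4R)-5,7-bis(benzyloxy)-2-[8-(benzyloxy)-2,2-dimethylspiro[chromane-4,2'-[1,3]dioxolan]-6-yl]chroman-4-ol | CC1(C)CC2(OCCO2)c2cc([C@H]3C[C@@H](O)c4c(OCc5ccccc5)cc(OCc5ccccc5)cc4O3)cc(OCc3ccccc3)c2O1
F8 | step 6 | 5,7-dihydroxy-2,2-dimethyl-4H-1,3-benzodioxin-4-one | CC1(C)OC(=O)c2c(O)cc(O)cc2O1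
F9 | step 6 | 5,7-bis(benzyloxy)-2,2-dimethyl-4H-1,3-benzodioxin-4-one | CC1(C)OC(=O)c2c(OCc3ccccc3)cc(OCc3ccccc3)cc2O1
F10 | step 6 | 2,4-bis(benzyloxy)-6-hydroxybenzoic acid | OC(=O)c1c(O)cc(OCc2ccccc2)cc1OCc1ccccc1
F11 | step 6 | trimethylsilyl 2,4-bis(benzyloxy)-6-(trimethylsilyloxy)benzoate | C[Si](C)(C)OC(=O)c1c(O[Si](C)(C)C)cc(OCc2ccccc2)cc1OCc1ccccc1
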